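**Strategy**

Both five-carbon units are traced back to oxygen-bound tertiary ethers on a single chalcone. Chalcone 7 carries a 1,1-dimethylallyl ether at O4' of ring A and a 1,1-dimethylpropargyl ether on the ring B oxygen. One heating operation shifts the first to C3' as the prenyl group and converts the second, through C3a–C3 bond formation and oxa-electrocyclisation, into a 2,2-dimethylchromene. This exploits the fact that each ring holds its C5 unit ortho to a phenolic oxygen: prenyl at C3' beside O4' (ring A) and C3–C2–C(CH3)2 at C3a beside O1 (ring B). Catalyst-controlled epoxidation, anti hydrolysis and a stereospecific 1,2-aryloxy shift then contract the pyran to the (2R,3R)-dihydrobenzofuran.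

Key step: step 5

Remarks on numbering and abbreviations: ring B positions follow the 2,3-dihydro-1-benzofuran numbering of the target (O1, C2, C3, C3a); chroman intermediates use chroman numbering (O1, C2, C3, C4). TBS = tert-butyldimethylsilyl. Mn(salen)Cl = [N,N'-bis(3,5-di-tert-butylsalicylidene)-(1S,2S)-cyclohexane-1,2-diaminato]manganese chloride, a complex of trivalent manganese.

Design remark: the C4 hydroxyl of the trans-diol is silylated before the C3 oxygen is made a leaving group, because a free neighbouring hydroxyl could re-close an epoxide or drive a semipinacol shift.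

**Route**

Step 1
Reactants: 1 4-hydroxybenzaldehyde; 2 3-chloro-3-methylbut-1-yne
Product: 3 4-(2-methylbut-3-yn-2-yloxy)benzaldehyde
Conditions: K2CO3, KI, CuI (cat.), acetone, 60 °C
Reagents that add atoms: 3-chloro-3-methylbut-1-yne (compound 2), C#CC(C)(C)Cl
Why: Copper-assisted Williamson-type propargylic etherification, in which the phenoxide captures the tertiary propargylic electrophile at the carbinol carbon while the non-enolisable aldehyde is inert to carbonate.

Step 2
Reactants: 4 2,4-dihydroxyacetophenone; 2 3-chloro-3-methylbut-1-yne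
Product: 5 1-[2-hydroxy-4-(2-methylbut-3-yn-2-yloxy)phenyl]ethanone
Conditions: K2CO3, KI, CuI (cat.), acetone, 60 °C
Reagents that add atoms: 3-chloro-3-methylbut-1-yne (compound 2), C#CC(C)(C)Cl
Why: The same propargylic etherification should occur only at the 4-OH, because the 2-OH is locked in a hydrogen bond to the acetyl carbonyl and is much less nucleophilic.

Step 3
Reactants: 5 1-[2-hydroxy-4-(2-methylbut-3-yn-2-yloxy)phenyl]ethanone
Product: 6 1-[2-hydroxy-4-(2-methylbut-3-en-2-yloxy)phenyl]ethanone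
Conditions: H2 (1 atm), Pd/CaCO3 poisoned with Pb(OAc)2, quinoline, EtOAc, rt
Reagents that add atoms: none
Why: Lindlar semihydrogenation adds one equivalent of hydrogen to the terminal alkyne and stops at the alkene, leaving the aryl ketone and the tertiary aryl ether untouched.

Step 4
Reactants: 6 1-[2-hydroxy-4-(2-methylbut-3-en-2-yloxy)phenyl]ethanone; 3 4-(2-methylbut-3-yn-2-yloxy)benzaldehyde
Product: 7 (E)-1-[2-hydroxy-4-(2-methylbut-3-en-2-yloxy)phenyl]-3-[4-(2-methylbut-3-yn-2-yloxy)phenyl]prop-2-en-1-one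
Conditions: KOH, EtOH/H2O, 0 °C to rt
Reagents that add atoms: none
Why: Claisen–Schmidt condensation, in which the methyl ketone enolate adds to the non-enolisable aldehyde and E1cB dehydration gives the conjugated E-enone, while both tertiary ethers are stable to hydroxide.

Step 5
Reactants: 7 (E)-1-[2-hydroxy-4-(2-methylbut-3-en-2-yloxy)phenyl]-3-[4-(2-methylbut-3-yn-2-yloxy)phenyl]prop-2-en-1-one
Product: 11 (E)-1-[2,4-dihydroxy-3-(3-methylbut-2-enyl)phenyl]-3-(2,2-dimethyl-2H-chromen-6-yl)prop-2-en-1-one, via ring A prenylphenol propargyl ether 8 (not isolated), via ortho-allenylphenol 9 (not isolated), via ortho-quinone methide 10 (not isolated)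
Conditions: PhNEt2 (degassed), 130 °C then 190 °C, Ar, sealed tube
Reagents that add atoms: none
Why: On ring A a chair-like [3,3] shift of the 1,1-dimethylallyl ether inverts the allyl unit, forms C3'–C1'' and, after tautomerisation, gives prenylphenol 8; at the higher temperature the propargyl ether of ring B undergoes its own [3,3] shift (forming C3a–C3) to an allenyl dienone that enolises to 9, and a 1,5-hydrogen shift then gives ortho-quinone methide 10. The pyran ring closes by a thermal six-electron (disrotatory) oxa-electrocyclisation of 10 that forms the O–C(CH3)2 bond. The closest known reaction types are the aromatic Claisen rearrangement of aryl 1,1-dimethylallyl ethers to ortho-prenylphenols and the thermal conversion of aryl 1,1-dimethylpropargyl ethers into 2,2-dimethylchromenes, combined here in a single thermal operation. No stereocentre is created. The step needs ring A to deliver the allyl unit to C3' and not C5', which the 2'-OH···O=C hydrogen bond secures by bond fixation, whereas both ortho carbons of ring B are equivalent. Geminal methyl substitution lowers the barrier of each sigmatropic step, and the weakly basic amine solvent should suppress acid-catalysed chroman and flavanone formation.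

Step 6
Reactants: 11 (E)-1-[2,4-dihydroxy-3-(3-methylbut-2-enyl)phenyl]-3-(2,2-dimethyl-2H-chromen-6-yl)prop-2-en-1-one
Product: 12 (E)-1-[2,4-bis(tert-butyldimethylsilyloxy)-3-(3-methylbut-2-enyl)phenyl]-3-(2,2-dimethyl-2H-chromen-6-yl)prop-2-en-1-one
Conditions: TBSOTf, 2,6-lutidine, CH2Cl2, 0 °C to rt
Reagents that add atoms: tert-butyldimethylsilyl trifluoromethanesulfonate, CC(C)(C)[Si](C)(C)OS(=O)(=O)C(F)(F)F
Why: Silyl ether formation with the reactive silyl triflate should overcome the hydrogen-bonded, doubly flanked 2'-OH, so that both phenols are masked before oxidation and sulfonylation.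

Step 7
Reactants: 12 (E)-1-[2,4-bis(tert-butyldimethylsilyloxy)-3-(3-methylbut-2-enyl)phenyl]-3-(2,2-dimethyl-2H-chromen-6-yl)prop-2-en-1-one
Product: 13 (E)-1-[2,4-bis(tert-butyldimethylsilyloxy)-3-(3-methylbut-2-enyl)phenyl]-3-[(3S,4S)-3,4-epoxy-2,2-dimethylchroman-6-yl]prop-2-en-1-one
Conditions: (S,S)-Mn(salen)Cl (5 mol %), mCPBA (1.1 equiv, added in portions), NMO, CH2Cl2, −78 °C
Reagents that add atoms: 3-chloroperoxybenzoic acid, OC(=O)c1cccc(Cl)c1 with the peroxy oxygen transferred, written as O=C(OO)c1cccc(Cl)c1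
Why: Jacobsen epoxidation, in which the manganese-oxo species prefers the cis-disubstituted aryl-conjugated chromene alkene over the electron-poor trans-enone and the isolated prenyl alkene, and the (S,S)-ligand steers side-on approach to the face that gives the (3S,4S)-epoxide, setting both stereocentres by catalyst control.

Step 8
Reactants: 13 (E)-1-[2,4-bis(tert-butyldimethylsilyloxy)-3-(3-methylbut-2-enyl)phenyl]-3-[(3S,4S)-3,4-epoxy-2,2-dimethylchroman-6-yl]prop-2-en-1-one
Product: 14 (E)-1-[2,4-bis(tert-butyldimethylsilyloxy)-3-(3-methylbut-2-enyl)phenyl]-3-[(3S,4R)-3,4-dihydroxy-2,2-dimethylchroman-6-yl]prop-2-en-1-one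
Conditions: 0.1 M aq. HClO4 (cat.), THF, 0 °C
Reagents that add atoms: water, O
Why: Acid-catalysed anti hydrolysis of a benzylic epoxide, in which water attacks C4 opposite the oxirane oxygen with inversion (4S to 4R) and leaves C3 untouched, the enone para to O1 damping benzylic cation character so that the opening should remain SN2-like.

Step 9
Reactants: 14 (E)-1-[2,4-bis(tert-butyldimethylsilyloxy)-3-(3-methylbut-2-enyl)phenyl]-3-[(3S,4R)-3,4-dihydroxy-2,2-dimethylchroman-6-yl]prop-2-en-1-one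
Product: 15 (E)-1-[2,4-bis(tert-butyldimethylsilyloxy)-3-(3-methylbut-2-enyl)phenyl]-3-[(3S,4R)-4-(tert-butyldimethylsilyloxy)-3-hydroxy-2,2-dimethylchroman-6-yl]prop-2-en-1-one
Conditions: TBSCl (1.1 equiv), imidazole, DMF, 0 °C
Reagents that add atoms: tert-butyldimethylsilyl chloride, CC(C)(C)[Si](C)(C)Cl
Why: Site-selective silyl ether formation, since the benzylic C4 hydroxyl is an ordinary secondary alcohol whereas the C3 hydroxyl is neopentyl-like beside the gem-dimethyl carbon, so the bulky silyl chloride should react at C4.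

Step 10
Reactants: 15 (E)-1-[2,4-bis(tert-butyldimethylsilyloxy)-3-(3-methylbut-2-enyl)phenyl]-3-[(3S,4R)-4-(tert-butyldimethylsilyloxy)-3-hydroxy-2,2-dimethylchroman-6-yl]prop-2-en-1-one
Product: 18 (E)-1-[2,4-bis(tert-butyldimethylsilyloxy)-3-(3-methylbut-2-enyl)phenyl]-3-[(2R,3R)-3-(tert-butyldimethylsilyloxy)-2-(2-hydroxypropan-2-yl)-2,3-dihydro-1-benzofuran-5-yl]prop-2-en-1-one, via C3 triflate 16 (not isolated), via bridged aryloxiranium triflate 17 (not isolated)
Conditions: Tf2O, 2,6-lutidine, CH2Cl2, −78 to −40 °C; then THF/H2O, NaHCO3, −40 °C to rt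
Reagents that add atoms: water, O
Why: Sulfonate solvolysis with anchimeric assistance (1,2-aryloxy shift, the ring contraction known for 2,2-dimethylchroman-3-yl sulfonates): the equatorial C3 triflate expected for the trans-diequatorial chroman lies anti-periplanar to the C2–O1 bond, so O1 displaces it from the rear with inversion to give oxiranium ion 17, which water opens at the tertiary carbon, making the new benzofuran C2 R and leaving the silyloxy-bearing carbon R.

Step 11
Reactants: 18 (E)-1-[2,4-bis(tert-butyldimethylsilyloxy)-3-(3-methylbut-2-enyl)phenyl]-3-[(2R,3R)-3-(tert-butyldimethylsilyloxy)-2-(2-hydroxypropan-2-yl)-2,3-dihydro-1-benzofuran-5-yl]prop-2-en-1-one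
Product: 19 Paratocarpin G, (E)-1-[2,4-dihydroxy-3-(3-methylbut-2-enyl)phenyl]-3-[(2R,3R)-3-hydroxy-2-(2-hydroxypropan-2-yl)-2,3-dihydro-1-benzofuran-5-yl]prop-2-en-1-one
Conditions: Bu4NF, AcOH, THF, 0 °C to rt
Reagents that add atoms: none
Why: Fluoride-mediated desilylation driven by the strong Si–F bond removes the two aryl and the one secondary alkyl silyl ether, the acetic acid buffer keeping the phenols protonated so that the 2'-hydroxychalcone should not cyclise to a flavanone and no stereocentre is touched.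

**Compound list**

1 | 4-hydroxybenzaldehyde | O=Cc1ccc(O)cc1 | starting material
2 | 3-chloro-3-methylbut-1-yne | C#CC(C)(C)Cl | starting material
3 | 4-(2-methylbut-3-yn-2-yloxy)benzaldehyde | C#CC(C)(C)Oc1ccc(C=O)cc1 | intermediate
4 | 2,4-dihydroxyacetophenone | CC(=O)c1ccc(O)cc1O | starting material
5 | 1-[2-hydroxy-4-(2-methylbut-3-yn-2-yloxy)phenyl]ethanone | CC(=O)c1ccc(OC(C)(C)C#C)cc1O | intermediate
6 | 1-[2-hydroxy-4-(2-methylbut-3-en-2-yloxy)phenyl]ethanone | CC(=O)c1ccc(OC(C)(C)C=C)cc1O | intermediate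
7 | (E)-1-[2-hydroxy-4-(2-methylbut-3-en-2-yloxy)phenyl]-3-[4-(2-methylbut-3-yn-2-yloxy)phenyl]prop-2-en-1-one | C=CC(C)(C)Oc1ccc(C(=O)/C=C/c2ccc(OC(C)(C)C#C)cc2)c(O)c1 | intermediate
8 | (E)-1-[2,4-dihydroxy-3-(3-methylbut-2-enyl)phenyl]-3-[4-(2-methylbut-3-yn-2-yloxy)phenyl]prop-2-en-1-one | CC(C)=CCc1c(O)ccc(C(=O)/C=C/c2ccc(OC(C)(C)C#C)cc2)c1O | intermediate
9 | (E)-1-[2,4-dihydroxy-3-(3-methylbut-2-enyl)phenyl]-3-[4-hydroxy-3-(3-methylbuta-1,2-dienyl)phenyl]prop-2-en-1-one | CC(C)=CCc1c(O)ccc(C(=O)/C=C/c2ccc(O)c(C=C=C(C)C)c2)c1O | intermediate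
10 | (E)-1-[2,4-dihydroxy-3-(3-methylbut-2-enyl)phenyl]-3-[(3Z)-3-(3-methylbut-2-enylidene)-4-oxocyclohexa-1,5-dien-1-yl]prop-2-en-1-one | CC(C)=CCc1c(O)ccc(C(=O)/C=C/C2=C/C(=C/C=C(C)C)C(=O)C=C2)c1O | intermediate
11 | (E)-1-[2,4-dihydroxy-3-(3-methylbut-2-enyl)phenyl]-3-(2,2-dimethyl-2H-chromen-6-yl)prop-2-en-1-one | CC(C)=CCc1c(O)ccc(C(=O)/C=C/c2ccc3c(c2)C=CC(C)(C)O3)c1O | intermediate
12 | (E)-1-[2,4-bis(tert-butyldimethylsilyloxy)-3-(3-methylbut-2-enyl)phenyl]-3-(2,2-dimethyl-2H-chromen-6-yl)prop-2-en-1-one | CC(C)=CCc1c(O[Si](C)(C)C(C)(C)C)ccc(C(=O)/C=C/c2ccc3c(c2)C=CC(C)(C)O3)c1O[Si](C)(C)C(C)(C)C | intermediate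
13 | (E)-1-[2,4-bis(tert-butyldimethylsilyloxy)-3-(3-methylbut-2-enyl)phenyl]-3-[(3S,4S)-3,4-epoxy-2,2-dimethylchroman-6-yl]prop-2-en-1-one | CC(C)=CCc1c(O[Si](C)(C)C(C)(C)C)ccc(C(=O)/C=C/c2ccc3c(c2)[C@@H]4O[C@@H]4C(C)(C)O3)c1O[Si](C)(C)C(C)(C)C | intermediate
14 | (E)-1-[2,4-bis(tert-butyldimethylsilyloxy)-3-(3-methylbut-2-enyl)phenyl]-3-[(3S,4R)-3,4-dihydroxy-2,2-dimethylchroman-6-yl]prop-2-en-1-one | CC(C)=CCc1c(O[Si](C)(C)C(C)(C)C)ccc(C(=O)/C=C/c2ccc3c(c2)[C@@H](O)[C@H](O)C(C)(C)O3)c1O[Si](C)(C)C(C)(C)C | intermediate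
15 | (E)-1-[2,4-bis(tert-butyldimethylsilyloxy)-3-(3-methylbut-2-enyl)phenyl]-3-[(3S,4R)-4-(tert-butyldimethylsilyloxy)-3-hydroxy-2,2-dimethylchroman-6-yl]prop-2-en-1-one | CC(C)=CCc1c(O[Si](C)(C)C(C)(C)C)ccc(C(=O)/C=C/c2ccc3c(c2)[C@@H](O[Si](C)(C)C(C)(C)C)[C@H](O)C(C)(C)O3)c1O[Si](C)(C)C(C)(C)C | intermediate
16 | (3S,4R)-6-{(E)-3-[2,4-bis(tert-butyldimethylsilyloxy)-3-(3-methylbut-2-enyl)phenyl]-3-oxoprop-1-enyl}-4-(tert-butyldimethylsilyloxy)-2,2-dimethylchroman-3-yl trifluoromethanesulfonate | CC(C)=CCc1c(O[Si](C)(C)C(C)(C)C)ccc(C(=O)/C=C/c2ccc3c(c2)[C@@H](O[Si](C)(C)C(C)(C)C)[C@H](OS(=O)(=O)C(F)(F)F)C(C)(C)O3)c1O[Si](C)(C)C(C)(C)C | intermediate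
17 | bridged aryloxiranium triflate in which O1 is bonded to the aryl carbon, to C(CH3)2 and to the former C3, the silyloxy carbon unchanged | CC(C)=CCc1c(O[Si](C)(C)C(C)(C)C)ccc(C(=O)/C=C/c2ccc3c(c2)[C@@H](O[Si](C)(C)C(C)(C)C)[C@@H]4C(C)(C)[O+]34)c1O[Si](C)(C)C(C)(C)C.[O-]S(=O)(=O)C(F)(F)F | intermediate
18 | (E)-1-[2,4-bis(tert-butyldimethylsilyloxy)-3-(3-methylbut-2-enyl)phenyl]-3-[(2R,3R)-3-(tert-butyldimethylsilyloxy)-2-(2-hydroxypropan-2-yl)-2,3-dihydro-1-benzofuran-5-yl]prop-2-en-1-one | CC(C)=CCc1c(O[Si](C)(C)C(C)(C)C)ccc(C(=O)/C=C/c2ccc3c(c2)[C@@H](O[Si](C)(C)C(C)(C)C)[C@H](C(C)(C)O)O3)c1O[Si](C)(C)C(C)(C)C | intermediate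
19 | Paratocarpin G, (E)-1-[2,4-dihydroxy-3-(3-methylbut-2-enyl)phenyl]-3-[(2R,3R)-3-hydroxy-2-(2-hydroxypropan-2-yl)-2,3-dihydro-1-benzofuran-5-yl]prop-2-en-1-one | CC(C)=CCc1c(O)ccc(C(=O)/C=C/c2ccc3c(c2)[C@@H](O)[C@H](C(C)(C)O)O3)c1O | target

**Step count and risks**

Total step count: 11. Longest linear sequence: 10 steps (2,4-dihydroxyacetophenone 4 through steps 2 to 11).

Steps most likely to fail:

1. Step 5 (two-directional cascade). The tertiary allyl group may be lost as isoprene before it migrates, ring A may deliver the allyl unit to C5', or the hot 2'-hydroxychalcone may isomerise to a flavanone. Fallback: the two rearrangements would be run on the separate halves before the enone exists. Setting out from ketone 6, heating (PhNEt2, 130–150 °C) should give 1-[2,4-dihydroxy-3-(3-methylbut-2-enyl)phenyl]ethanone F1. Setting out from aldehyde 3, heating (PhNEt2, 190 °C) should give 2,2-dimethyl-2H-chromene-6-carbaldehyde F2. Claisen–Schmidt condensation of F1 with F2 (excess KOH, EtOH/H2O) should then give chalcone 11, where the route is rejoined.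

2. Step 10 (ring contraction). The cationic rearrangement may take another course: migration of the other anti-periplanar ring bond (C4–C4a) pushed by the C4 oxygen, participation of the silyl ether oxygen, or proton loss from the tertiary cation instead of hydration. Fallback: the C4 oxygen would be carried as an electron-poor ester that cannot stabilise a cation at C4. Setting out from diol 14, acylation of the benzylic hydroxyl (4-nitrobenzoyl chloride, pyridine, CH2Cl2, −20 °C) should give the (3S,4R)-3-hydroxy-4-(4-nitrobenzoyloxy)chroman F3. Triflation (Tf2O, 2,6-lutidine) should give its C3 trifluoromethanesulfonate F4, and aqueous solvolysis (THF/H2O, NaHCO3) should give the (2R,3R)-3-(4-nitrobenzoyloxy)-2-(2-hydroxypropan-2-yl)dihydrobenzofuran F5. K2CO3 in MeOH should then cleave the ester and both aryl silyl ethers to give 19, where the route is rejoined.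

3. Step 9 (site-selective silylation). Discrimination between the two secondary hydroxyls may be poor, giving the regioisomeric or the doubly silylated ether. Fallback: the C4 oxygen would be differentiated at the epoxide stage instead of by selective protection. Setting out from epoxide 13, ring opening at C4 with 4-methoxybenzyl alcohol (Bi(OTf)3 cat., CH2Cl2, 0 °C) should give the (3S,4R)-3-hydroxy-4-(4-methoxybenzyloxy)chroman F6. Triflation should give its C3 trifluoromethanesulfonate F7, and aqueous solvolysis as in step 10 should give the (2R,3R)-3-(4-methoxybenzyloxy)-2-(2-hydroxypropan-2-yl)dihydrobenzofuran F8. Oxidative debenzylation (DDQ, CH2Cl2/pH 7 buffer) should give the bis-silylated (2R,3R)-diol F9, and Bu4NF/AcOH should give 19, where the route is rejoined.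

**Further compounds**

F1 | step 5 | 1-[2,4-dihydroxy-3-(3-methylbut-2-enyl)phenyl]ethanone | CC(=O)c1ccc(O)c(CC=C(C)C)c1O
F2 | step 5 | 2,2-dimethyl-2H-chromene-6-carbaldehyde | CC1(C)C=Cc2cc(C=O)ccc2O1
F3 | step 10 | (E)-1-[2,4-bis(tert-butyldimethylsilyloxy)-3-(3-methylbut-2-enyl)phenyl]-3-[(3S,4R)-3-hydroxy-2,2-dimethyl-4-(4-nitrobenzoyloxy)chroman-6-yl]prop-2-en-1-one | CC(C)=CCc1c(O[Si](C)(C)C(C)(C)C)ccc(C(=O)/C=C/c2ccc3c(c2)[C@@H](OC(=O)c4ccc(cc4)[N+](=O)[O-])[C@H](O)C(C)(C)O3)c1O[Si](C)(C)C(C)(C)C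
F4 | step 10 | C3 trifluoromethanesulfonate of F3, (3S,4R) | CC(C)=CCc1c(O[Si](C)(C)C(C)(C)C)ccc(C(=O)/C=C/c2ccc3c(c2)[C@@H](OC(=O)c4ccc(cc4)[N+](=O)[O-])[C@H](OS(=O)(=O)C(F)(F)F)C(C)(C)O3)c1O[Si](C)(C)C(C)(C)C
F5 | step 10 | (E)-1-[2,4-bis(tert-butyldimethylsilyloxy)-3-(3-methylbut-2-enyl)phenyl]-3-[(2R,3R)-2-(2-hydroxypropan-2-yl)-3-(4-nitrobenzoyloxy)-2,3-dihydro-1-benzofuran-5-yl]prop-2-en-1-one | CC(C)=CCc1c(O[Si](C)(C)C(C)(C)C)ccc(C(=O)/C=C/c2ccc3c(c2)[C@@H](OC(=O)c4ccc(cc4)[N+](=O)[O-])[C@H](C(C)(C)O)O3)c1O[Si](C)(C)C(C)(C)C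
F6 | step 9 | (E)-1-[2,4-bis(tert-butyldimethylsilyloxy)-3-(3-methylbut-2-enyl)phenyl]-3-[(3S,4R)-3-hydroxy-4-(4-methoxybenzyloxy)-2,2-dimethylchroman-6-yl]prop-2-en-1-one | CC(C)=CCc1c(O[Si](C)(C)C(C)(C)C)ccc(C(=O)/C=C/c2ccc3c(c2)[C@@H](OCc4ccc(OC)cc4)[C@H](O)C(C)(C)O3)c1O[Si](C)(C)C(C)(C)C
F7 | step 9 | C3 trifluoromethanesulfonate of F6, (3S,4R) | CC(C)=CCc1c(O[Si](C)(C)C(C)(C)C)ccc(C(=O)/C=C/c2ccc3c(c2)[C@@H](OCc4ccc(OC)cc4)[C@H](OS(=O)(=O)C(F)(F)F)C(C)(C)O3)c1O[Si](C)(C)C(C)(C)C
F8 | step 9 | (E)-1-[2,4-bis(tert-butyldimethylsilyloxy)-3-(3-methylbut-2-enyl)phenyl]-3-[(2R,3R)-2-(2-hydroxypropan-2-yl)-3-(4-methoxybenzyloxy)-2,3-dihydro-1-benzofuran-5-yl]prop-2-en-1-one | CC(C)=CCc1c(O[Si](C)(C)C(C)(C)C)ccc(C(=O)/C=C/c2ccc3c(c2)[C@@H](OCc4ccc(OC)cc4)[C@H](C(C)(C)O)O3)c1O[Si](C)(C)C(C)(C)C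
F9 | step 9 | (E)-1-[2,4-bis(tert-butyldimethylsilyloxy)-3-(3-methylbut-2-enyl)phenyl]-3-[(2R,3R)-3-hydroxy-2-(2-hydroxypropan-2-yl)-2,3-dihydro-1-benzofuran-5-yl]prop-2-en-1-one | CC(C)=CCc1c(O[Si](C)(C)C(C)(C)C)ccc(C(=O)/C=C/c2ccc3c(c2)[C@@H](O)[C@H](C(C)(C)O)O3)c1O[Si](C)(C)C(C)(C)C
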